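**Retrosynthetic overview**

1. Ring letters: A and G are the two dihydroxyphenoxy rings (A on the dioxin side), B is the benzo ring of the dioxin that carries A, C is the 1,4-dioxin, D is the central benzene shared by C and the furan E, F is the outer benzo ring of the dibenzofuran and carries G.
2. Ring C is closed late by a dehydrogenative C–O coupling between the ring B hydroxyl and an unfunctionalised C–H of ring D, so that carbon never carries a leaving group.
3. Enabling feature: the hydroxyl carbons of ring D and ring F (C-3 and C-7 of the dibenzofuran) are each para to the ring D–ring F bond. Two-electron oxidation of this pair gives an extended quinone in which ring D C-2 (between the C-3 carbonyl and C-1, which holds the ether oxygen to ring B) is a 1,8-acceptor within reach of the ring B hydroxyl.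
4. Ring E is closed before that, at its C–C bond, by decarboxylative C–H arylation of a 2,6-bis(aryloxy)benzoic acid.
5. All ethers at rings B and D come from 2,6-difluorobenzaldehydes by SNAr, the formyl group then becoming OH (ring B) or the biaryl carbon (ring D); order: A–B ether, B–D and D–F ethers, ring E, ring C, global demethylation.

Key step: step 17

Assumption: the difluorobenzaldehydes 1, 9 and 11 are taken as purchasable; the target has no stereocentre, so none has to be set.

**Route**

Step 1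
Reactants: 1 2,6-difluoro-3,5-dimethoxybenzaldehyde; 2 3,5-dimethoxyphenol
Product: 3 2-(3,5-dimethoxyphenoxy)-6-fluoro-3,5-dimethoxybenzaldehyde
Conditions: K2CO3, DMSO, 90 °C
Reagents that add atoms: none
Why: Nucleophilic aromatic substitution (SNAr) of a fluoride ortho to the formyl group; the aryloxy group that enters donates into the carbonyl and should hold the reaction at the mono-ether.

Step 2
Reactants: 3 2-(3,5-dimethoxyphenoxy)-6-fluoro-3,5-dimethoxybenzaldehyde
Product: 4 2-(3,5-dimethoxyphenoxy)-3,5-dimethoxy-6-[(4-methoxyphenyl)methoxy]benzaldehyde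
Conditions: 4-methoxybenzyl alcohol, NaH, THF/DMF, 0 °C to rt
Reagents that add atoms: 4-methoxybenzyl alcohol, COc1ccc(CO)cc1
Why: A second SNAr with the more nucleophilic alkoxide displaces the remaining fluoride (a better leaving group than the aryloxide) and puts an acid-labile mask on the oxygen that will later join ring D.

Step 3
Reactants: 4 2-(3,5-dimethoxyphenoxy)-3,5-dimethoxy-6-[(4-methoxyphenyl)methoxy]benzaldehyde
Product: 6 2-(3,5-dimethoxyphenoxy)-3,5-dimethoxy-6-[(4-methoxyphenyl)methoxy]phenol, via aryl formate 5 (not isolated)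
Conditions: mCPBA, CH2Cl2, 0 °C; aqueous NaHCO3 wash; then K2CO3 (cat.), MeOH, rt
Reagents that add atoms: mCPBA, OOC(=O)c1cccc(Cl)c1
Why: Baeyer–Villiger (Dakin-type) oxidation, in which the electron-rich aryl group migrates to give the formate; methanolysis then frees the phenol that becomes the dioxin oxygen of ring B.

Step 4
Reactants: 6 2-(3,5-dimethoxyphenoxy)-3,5-dimethoxy-6-[(4-methoxyphenyl)methoxy]phenol
Product: 7 2-(benzyloxy)-1-(3,5-dimethoxyphenoxy)-4,6-dimethoxy-3-[(4-methoxyphenyl)methoxy]benzene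
Conditions: BnBr, K2CO3, DMF, 50 °C
Reagents that add atoms: benzyl bromide, BrCc1ccccc1
Why: Williamson etherification protects this oxygen as a benzyl ether that lasts until step 16.

Step 5
Reactants: 7 2-(benzyloxy)-1-(3,5-dimethoxyphenoxy)-4,6-dimethoxy-3-[(4-methoxyphenyl)methoxy]benzene
Product: 8 2-(benzyloxy)-3-(3,5-dimethoxyphenoxy)-4,6-dimethoxyphenol
Conditions: TFA, Et3SiH, CH2Cl2, 0 °C
Reagents that add atoms: none
Why: Acidolysis of the 4-methoxybenzyl ether with triethylsilane as cation trap (ionic hydrogenation) frees the one phenol needed for step 11, while benzyl and diaryl ethers are stable to dilute TFA.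

Step 6
Reactants: 9 2,6-difluoro-4-hydroxybenzaldehyde
Product: 10 4-(benzyloxy)-2,6-difluorobenzaldehyde
Conditions: BnBr, K2CO3, DMF, rt
Reagents that add atoms: benzyl bromide, BrCc1ccccc1
Why: Williamson etherification of the acidic para-hydroxyl gives the symmetrical ring D electrophile.

Step 7
Reactants: 11 2,6-difluoro-4-methoxybenzaldehyde
Product: 12 2,6-bis(benzyloxy)-4-methoxybenzaldehyde
Conditions: BnOH, NaH, DMF, 0 to 60 °C
Reagents that add atoms: benzyl alcohol, OCc1ccccc1
Why: Twofold SNAr of sodium benzyl oxide at the two formyl-activated fluorides.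

Step 8
Reactants: 12 2,6-bis(benzyloxy)-4-methoxybenzaldehyde
Product: 14 2,6-bis(benzyloxy)-4-methoxyphenol, via aryl formate 13 (not isolated)
Conditions: mCPBA, CH2Cl2, 0 °C; aqueous NaHCO3 wash; then K2CO3 (cat.), MeOH, rt, argon
Reagents that add atoms: mCPBA, OOC(=O)c1cccc(Cl)c1
Why: Baeyer–Villiger (Dakin-type) oxidation of a 2,4,6-trialkoxybenzaldehyde, for which aryl migration is strongly favoured, followed by formate methanolysis.

Step 9
Reactants: 14 2,6-bis(benzyloxy)-4-methoxyphenol; 15 1-bromo-3,5-dimethoxybenzene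
Product: 16 1,3-bis(benzyloxy)-2-(3,5-dimethoxyphenoxy)-5-methoxybenzene
Conditions: CuI (cat.), picolinic acid (cat.), K3PO4, DMSO, 90 °C, argon
Reagents that add atoms: none
Why: Ullmann-type copper-catalysed diaryl ether synthesis with the picolinic acid ligand system, which is known to couple 2,6-disubstituted phenols with aryl bromides.

Step 10
Reactants: 16 1,3-bis(benzyloxy)-2-(3,5-dimethoxyphenoxy)-5-methoxybenzene
Product: 17 2-(3,5-dimethoxyphenoxy)-5-methoxybenzene-1,3-diol
Conditions: H2 (1 atm), Pd/C, EtOAc/MeOH, rt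
Reagents that add atoms: none
Why: Hydrogenolysis of the two benzyl ethers gives a symmetrical diol with two equivalent hydroxyls, while methyl and diaryl ethers are untouched.

Step 11
Reactants: 8 2-(benzyloxy)-3-(3,5-dimethoxyphenoxy)-4,6-dimethoxyphenol; 10 4-(benzyloxy)-2,6-difluorobenzaldehyde
Product: 18 4-(benzyloxy)-2-[2-(benzyloxy)-3-(3,5-dimethoxyphenoxy)-4,6-dimethoxyphenoxy]-6-fluorobenzaldehyde
Conditions: K2CO3, DMF, 80 °C, argon
Reagents that add atoms: none
Why: SNAr of the hindered phenoxide at one of two equivalent formyl-activated fluorides; the hindered partner is used in the easier first substitution, and the first aryloxy group slows the second.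

Step 12
Reactants: 18 4-(benzyloxy)-2-[2-(benzyloxy)-3-(3,5-dimethoxyphenoxy)-4,6-dimethoxyphenoxy]-6-fluorobenzaldehyde; 17 2-(3,5-dimethoxyphenoxy)-5-methoxybenzene-1,3-diol
Product: 19 4-(benzyloxy)-2-[2-(benzyloxy)-3-(3,5-dimethoxyphenoxy)-4,6-dimethoxyphenoxy]-6-[2-(3,5-dimethoxyphenoxy)-3-hydroxy-5-methoxyphenoxy]benzaldehyde
Conditions: 17 (3 equiv), Cs2CO3, DMSO, 110 °C, argon
Reagents that add atoms: none
Why: SNAr at the second formyl-activated fluoride by the mono-phenoxide of the symmetrical diol, used in excess so that each diol reacts once; its two hydroxyls are equivalent, so no regiochemical question arises.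

Step 13
Reactants: 19 4-(benzyloxy)-2-[2-(benzyloxy)-3-(3,5-dimethoxyphenoxy)-4,6-dimethoxyphenoxy]-6-[2-(3,5-dimethoxyphenoxy)-3-hydroxy-5-methoxyphenoxy]benzaldehyde
Product: 20 4-(benzyloxy)-2-[2-(benzyloxy)-3-(3,5-dimethoxyphenoxy)-4,6-dimethoxyphenoxy]-6-[3-(benzyloxy)-2-(3,5-dimethoxyphenoxy)-5-methoxyphenoxy]benzaldehyde
Conditions: BnBr, K2CO3, DMF, rt
Reagents that add atoms: benzyl bromide, BrCc1ccccc1
Why: Williamson etherification masks the remaining ring F phenol so that no free phenol is exposed to the silver and palladium steps.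

Step 14
Reactants: 20 4-(benzyloxy)-2-[2-(benzyloxy)-3-(3,5-dimethoxyphenoxy)-4,6-dimethoxyphenoxy]-6-[3-(benzyloxy)-2-(3,5-dimethoxyphenoxy)-5-methoxyphenoxy]benzaldehyde
Product: 21 4-(benzyloxy)-2-[2-(benzyloxy)-3-(3,5-dimethoxyphenoxy)-4,6-dimethoxyphenoxy]-6-[3-(benzyloxy)-2-(3,5-dimethoxyphenoxy)-5-methoxyphenoxy]benzoic acid
Conditions: Ag2O, aqueous NaOH, THF/EtOH, 40 °C; then HCl
Reagents that add atoms: silver oxide Ag2O, [Ag+].[Ag+].[O-2]
Why: Silver oxide oxidation of the aldehyde to the acid (Tollens-type), chosen because it generates no electrophilic halogen that could attack the trialkoxyarene rings.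

Step 15
Reactants: 21 4-(benzyloxy)-2-[2-(benzyloxy)-3-(3,5-dimethoxyphenoxy)-4,6-dimethoxyphenoxy]-6-[3-(benzyloxy)-2-(3,5-dimethoxyphenoxy)-5-methoxyphenoxy]benzoic acid
Product: 22 3,7-bis(benzyloxy)-1-[2-(benzyloxy)-3-(3,5-dimethoxyphenoxy)-4,6-dimethoxyphenoxy]-6-(3,5-dimethoxyphenoxy)-9-methoxydibenzo[b,d]furan
Conditions: Pd(O2CCF3)2 (15 mol %), Ag2CO3 (3 equiv), DMSO/1,4-dioxane, 150 °C
Reagents that add atoms: none
Why: Palladium-catalysed decarboxylative intramolecular C–H arylation, known for ortho-substituted 2-aryloxybenzoic acids, closes ring E at its C–C bond; the aryl-palladium can only reach the single C–H ortho to the ether oxygen on ring F, because ring B has no ortho hydrogen, and Ag2CO3 returns zerovalent palladium to divalent palladium.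

Step 16
Reactants: 22 3,7-bis(benzyloxy)-1-[2-(benzyloxy)-3-(3,5-dimethoxyphenoxy)-4,6-dimethoxyphenoxy]-6-(3,5-dimethoxyphenoxy)-9-methoxydibenzo[b,d]furan
Product: 23 1-[3-(3,5-dimethoxyphenoxy)-2-hydroxy-4,6-dimethoxyphenoxy]-6-(3,5-dimethoxyphenoxy)-9-methoxydibenzo[b,d]furan-3,7-diol
Conditions: H2 (1 atm), Pd/C, EtOAc/MeOH, rt; work-up under argon
Reagents that add atoms: none
Why: Hydrogenolysis removes the three benzyl ethers and frees exactly the three hydroxyls the key step needs (ring D, ring F, ring B), while the seven methyl ethers stay.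

Step 17
Reactants: 23 1-[3-(3,5-dimethoxyphenoxy)-2-hydroxy-4,6-dimethoxyphenoxy]-6-(3,5-dimethoxyphenoxy)-9-methoxydibenzo[b,d]furan-3,7-diol
Product: 25 hepta-O-methylphlorofucofuroeckol A (free hydroxyls on ring D and on ring F next to the ring G ether), via extended quinone 24 (not isolated)
Conditions: DDQ (1.05 equiv), 1,4-dioxane, 10 °C to rt, argon
Reagents that add atoms: none
Why: Proposed new method: DDQ should take two electrons and two protons from the ring D and ring F hydroxyls, which both stand para to the biaryl bond, and give the extended dibenzofuran quinone 24; there the ring D carbon between the C=O carbon and the carbon bearing the ether oxygen to ring B is the end of a 1,8-acceptor system, the ring B hydroxyl adds to it, and a proton shift re-aromatises ring D, so the net change is a dehydrogenative C–H/O–H coupling with polarity reversal of a normally nucleophilic phloroglucinol carbon. The closest known reaction types are the oxidation of hydroquinones and 4,4'-biphenols to quinones and diphenoquinones followed by conjugate addition of oxygen nucleophiles ortho to the quinone oxygen, and the oxidative intramolecular oxa-Michael cyclisation of hydroquinones with a tethered hydroxyl. Ring C (the 1,4-dioxin) closes in a 6-endo-trig mode by this C–O bond, and no stereocentre is formed. Site selectivity is needed among the electron-rich C–H positions of rings A, D, F and G; it is secured because only the dibenzofuran unit is raised to the quinone level, the only hydroxyl left is that of ring B, and from it only this ring D carbon can be reached through a six-membered transition state that ends in an aromatic product, whereas addition at the neighbouring ring-fusion carbon gives a quinol ether that cannot aromatise and should revert. The methyl ethers on ring B keep its other oxygens from closing an isomeric dioxin, and one equivalent of oxidant suffices because the cyclisation consumes the quinone.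

Step 18
Reactants: 25 hepta-O-methylphlorofucofuroeckol A
Product: 26 phlorofucofuroeckol A
Conditions: BBr3, CH2Cl2, −78 °C to rt; then MeOH/H2O
Reagents that add atoms: none
Why: Lewis-acid cleavage of the seven aryl methyl ethers with BBr3 (demethylation via aryloxyboranes and bromomethane), to which diaryl ether, dibenzofuran and dibenzodioxin linkages are inert.

**Compound list**

1 | 2,6-difluoro-3,5-dimethoxybenzaldehyde | O=Cc1c(F)c(OC)cc(OC)c1F | starting material
2 | 3,5-dimethoxyphenol | COc1cc(O)cc(OC)c1 | starting material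
3 | 2-(3,5-dimethoxyphenoxy)-6-fluoro-3,5-dimethoxybenzaldehyde | O=Cc1c(F)c(OC)cc(OC)c1Oc1cc(OC)cc(OC)c1 | intermediate
4 | 2-(3,5-dimethoxyphenoxy)-3,5-dimethoxy-6-[(4-methoxyphenyl)methoxy]benzaldehyde | O=Cc1c(OCc2ccc(OC)cc2)c(OC)cc(OC)c1Oc1cc(OC)cc(OC)c1 | intermediate
5 | 2-(3,5-dimethoxyphenoxy)-3,5-dimethoxy-6-[(4-methoxyphenyl)methoxy]phenyl formate | O=COc1c(OCc2ccc(OC)cc2)c(OC)cc(OC)c1Oc1cc(OC)cc(OC)c1 | intermediate
6 | 2-(3,5-dimethoxyphenoxy)-3,5-dimethoxy-6-[(4-methoxyphenyl)methoxy]phenol | Oc1c(OCc2ccc(OC)cc2)c(OC)cc(OC)c1Oc1cc(OC)cc(OC)c1 | intermediate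
7 | 2-(benzyloxy)-1-(3,5-dimethoxyphenoxy)-4,6-dimethoxy-3-[(4-methoxyphenyl)methoxy]benzene | c1ccccc1COc1c(OCc2ccc(OC)cc2)c(OC)cc(OC)c1Oc1cc(OC)cc(OC)c1 | intermediate
8 | 2-(benzyloxy)-3-(3,5-dimethoxyphenoxy)-4,6-dimethoxyphenol | Oc1c(OC)cc(OC)c(Oc2cc(OC)cc(OC)c2)c1OCc1ccccc1 | intermediate
9 | 2,6-difluoro-4-hydroxybenzaldehyde | O=Cc1c(F)cc(O)cc1F | starting material
10 | 4-(benzyloxy)-2,6-difluorobenzaldehyde | O=Cc1c(F)cc(OCc2ccccc2)cc1F | intermediate
11 | 2,6-difluoro-4-methoxybenzaldehyde | COc1cc(F)c(C=O)c(F)c1 | starting material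
12 | 2,6-bis(benzyloxy)-4-methoxybenzaldehyde | COc1cc(OCc2ccccc2)c(C=O)c(OCc2ccccc2)c1 | intermediate
13 | 2,6-bis(benzyloxy)-4-methoxyphenyl formate | COc1cc(OCc2ccccc2)c(OC=O)c(OCc2ccccc2)c1 | intermediate
14 | 2,6-bis(benzyloxy)-4-methoxyphenol | COc1cc(OCc2ccccc2)c(O)c(OCc2ccccc2)c1 | intermediate
15 | 1-bromo-3,5-dimethoxybenzene | COc1cc(Br)cc(OC)c1 | starting material
16 | 1,3-bis(benzyloxy)-2-(3,5-dimethoxyphenoxy)-5-methoxybenzene | COc1cc(OCc2ccccc2)c(Oc2cc(OC)cc(OC)c2)c(OCc2ccccc2)c1 | intermediate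
17 | 2-(3,5-dimethoxyphenoxy)-5-methoxybenzene-1,3-diol | COc1cc(O)c(Oc2cc(OC)cc(OC)c2)c(O)c1 | intermediate
18 | 4-(benzyloxy)-2-[2-(benzyloxy)-3-(3,5-dimethoxyphenoxy)-4,6-dimethoxyphenoxy]-6-fluorobenzaldehyde | O=Cc1c(F)cc(OCc2ccccc2)cc1Oc1c(OC)cc(OC)c(Oc2cc(OC)cc(OC)c2)c1OCc1ccccc1 | intermediate
19 | 4-(benzyloxy)-2-[2-(benzyloxy)-3-(3,5-dimethoxyphenoxy)-4,6-dimethoxyphenoxy]-6-[2-(3,5-dimethoxyphenoxy)-3-hydroxy-5-methoxyphenoxy]benzaldehyde | O=Cc1c(Oc2cc(OC)cc(O)c2Oc2cc(OC)cc(OC)c2)cc(OCc2ccccc2)cc1Oc1c(OC)cc(OC)c(Oc2cc(OC)cc(OC)c2)c1OCc1ccccc1 | intermediate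
20 | 4-(benzyloxy)-2-[2-(benzyloxy)-3-(3,5-dimethoxyphenoxy)-4,6-dimethoxyphenoxy]-6-[3-(benzyloxy)-2-(3,5-dimethoxyphenoxy)-5-methoxyphenoxy]benzaldehyde | O=Cc1c(Oc2cc(OC)cc(OCc3ccccc3)c2Oc2cc(OC)cc(OC)c2)cc(OCc2ccccc2)cc1Oc1c(OC)cc(OC)c(Oc2cc(OC)cc(OC)c2)c1OCc1ccccc1 | intermediate
21 | 4-(benzyloxy)-2-[2-(benzyloxy)-3-(3,5-dimethoxyphenoxy)-4,6-dimethoxyphenoxy]-6-[3-(benzyloxy)-2-(3,5-dimethoxyphenoxy)-5-methoxyphenoxy]benzoic acid | OC(=O)c1c(Oc2cc(OC)cc(OCc3ccccc3)c2Oc2cc(OC)cc(OC)c2)cc(OCc2ccccc2)cc1Oc1c(OC)cc(OC)c(Oc2cc(OC)cc(OC)c2)c1OCc1ccccc1 | intermediate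
22 | 3,7-bis(benzyloxy)-1-[2-(benzyloxy)-3-(3,5-dimethoxyphenoxy)-4,6-dimethoxyphenoxy]-6-(3,5-dimethoxyphenoxy)-9-methoxydibenzo[b,d]furan | c1(Oc2c(OC)cc(OC)c(Oc3cc(OC)cc(OC)c3)c2OCc2ccccc2)cc(OCc2ccccc2)cc2oc3c(Oc4cc(OC)cc(OC)c4)c(OCc4ccccc4)cc(OC)c3c12 | intermediate
23 | 1-[3-(3,5-dimethoxyphenoxy)-2-hydroxy-4,6-dimethoxyphenoxy]-6-(3,5-dimethoxyphenoxy)-9-methoxydibenzo[b,d]furan-3,7-diol | c1(Oc2c(OC)cc(OC)c(Oc3cc(OC)cc(OC)c3)c2O)cc(O)cc2oc3c(Oc4cc(OC)cc(OC)c4)c(O)cc(OC)c3c12 | intermediate
24 | 1-[3-(3,5-dimethoxyphenoxy)-2-hydroxy-4,6-dimethoxyphenoxy]-6-(3,5-dimethoxyphenoxy)-9-methoxydibenzo[b,d]furan-3,7-dione (extended quinone) | O=C1C=C(Oc2c(OC)cc(OC)c(Oc3cc(OC)cc(OC)c3)c2O)C2=C3C(OC)=CC(=O)C(Oc4cc(OC)cc(OC)c4)=C3OC2=C1 | intermediate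
25 | hepta-O-methylphlorofucofuroeckol A (methyl ethers on rings A, B, G and on the ring F oxygen peri to ring D; free hydroxyls on ring D and on ring F next to the ring G ether) | COc1cc(OC)cc(Oc2c(OC)cc(OC)c3c2Oc2c(O)cc4oc5c(Oc6cc(OC)cc(OC)c6)c(O)cc(OC)c5c4c2O3)c1 | intermediate
26 | phlorofucofuroeckol A | Oc1cc(O)cc(Oc2c(O)cc(O)c3c2Oc2c(O)cc4oc5c(Oc6cc(O)cc(O)c6)c(O)cc(O)c5c4c2O3)c1 | target

**Step count and risks**

Total step count: 18. Longest linear sequence: 13 steps (steps 1 to 5, then 11 to 18).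

Steps most likely to fail:

1. Step 17 (Proposed new method). The oxidant may take one electron from the hindered ring B phenol instead of two from the dibenzofuran diol, leading to radical coupling between molecules. Alternatively the quinone may form but be consumed by intermolecular additions before the ring B hydroxyl closes, or reversible spiro-ketal formation at the ether-bearing ring D carbon may let the aryl group migrate between the two ring B oxygens. Fallback with known chemistry, setting out from 23 and returning at 25: phenoxide-directed iodination of 23 (I2, morpholine, CH2Cl2/MeOH, 0 °C) should iodinate the positions ortho to the two dibenzofuran hydroxyls and give the 2,4,8-triiodo derivative of 23 F1. Intramolecular Ullmann etherification (CuI, N,N-dimethylglycine, Cs2CO3, 1,4-dioxane, 90 °C) can only engage the iodide next to the ring B ether and should give the 4,8-diiodo dioxin F2. Hydrodeiodination (H2, Pd/C, Et3N, MeOH) then removes the remaining iodine, and any iodine taken up by ring B, to give 25.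

2. Step 15. Protodecarboxylation of the aryl-silver or aryl-palladium species may outrun C–H cleavage on ring F and return the arene without the biaryl bond. Fallback, setting out from 20 and returning at 22: Baeyer–Villiger oxidation of 20 (mCPBA, CH2Cl2, 0 °C; then K2CO3, MeOH) should give the phenol F3, triflation (Tf2O, pyridine, CH2Cl2, 0 °C) the aryl triflate F4, and intramolecular direct arylation (Pd(OAc)2, PCy3·HBF4, K2CO3, DMA, 130 °C) closes ring E through a concerted metalation–deprotonation at the same ring F C–H to give 22.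

3. Step 9. The electron-rich trialkoxyphenoxide may be oxidised to a quinone by copper and traces of air, and C–O bond formation at a phenoxide flanked by two benzyloxy groups may be slow. Fallback, setting out from 14 and returning at 16: metal-free O-arylation with a diaryliodonium salt. Purchased 1-iodo-3,5-dimethoxybenzene is oxidised in one pot (mCPBA, TsOH·H2O, MeCN, then 1,3,5-trimethoxybenzene) to (3,5-dimethoxyphenyl)(2,4,6-trimethoxyphenyl)iodonium tosylate F5. With 14 and K2CO3 in toluene at 50 °C this transfers the less electron-rich 3,5-dimethoxyphenyl group to oxygen by ligand coupling and gives 16.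

**Further compounds**

F1 | step 17 | 2,4,8-triiodo derivative of 23 | c1(Oc2c(OC)cc(OC)c(Oc3cc(OC)cc(OC)c3)c2O)c(I)c(O)c(I)c2oc3c(Oc4cc(OC)cc(OC)c4)c(O)c(I)c(OC)c3c12
F2 | step 17 | diiodo derivative of 25 (iodine ortho to each free hydroxyl, on ring D and ring F) | COc1cc(OC)cc(Oc2c(OC)cc(OC)c3c2Oc2c(O)c(I)c4oc5c(Oc6cc(OC)cc(OC)c6)c(O)c(I)c(OC)c5c4c2O3)c1
F3 | step 15 | 4-(benzyloxy)-2-[2-(benzyloxy)-3-(3,5-dimethoxyphenoxy)-4,6-dimethoxyphenoxy]-6-[3-(benzyloxy)-2-(3,5-dimethoxyphenoxy)-5-methoxyphenoxy]phenol | Oc1c(Oc2cc(OC)cc(OCc3ccccc3)c2Oc2cc(OC)cc(OC)c2)cc(OCc2ccccc2)cc1Oc1c(OC)cc(OC)c(Oc2cc(OC)cc(OC)c2)c1OCc1ccccc1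
F4 | step 15 | trifluoromethanesulfonate of F3 | O=S(=O)(Oc1c(Oc2cc(OC)cc(OCc3ccccc3)c2Oc2cc(OC)cc(OC)c2)cc(OCc2ccccc2)cc1Oc1c(OC)cc(OC)c(Oc2cc(OC)cc(OC)c2)c1OCc1ccccc1)C(F)(F)F
F5 | step 9 | (3,5-dimethoxyphenyl)(2,4,6-trimethoxyphenyl)iodonium 4-methylbenzenesulfonate | COc1cc(OC)cc([I+]c2c(OC)cc(OC)cc2OC)c1.Cc1ccc(cc1)S(=O)(=O)[O-]
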